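**Plan**
Cuts: C11=C12 (Wittig) into a ring A C15 phosphonium salt and the C25 aldehyde β-apo-12'-carotenal; C11'=C12' of that aldehyde (Wittig) into the ring B C15 salt and a C10 trienedial; the O–C(acyl) bond at C3; C9–C10 and C9'–C10' (vinyl Grignard additions).
No ring is formed: ring A is bought as α-ionone (C3 oxidised, C4=C5 moved to C5=C6) and ring B as β-ionone.
Forward: ring A C13 → C15 diol → C3 oleate → salt; ring B C13 → C15 salt, + C10 → C25; C15 + C25 → C40 ester.
Enabling feature: C3 of ring A is the only stereocentre, a secondary carbinol carbon (one H) between C2H2 (next to quaternary C1) and C4H2 (next to sp2 C5). Its oxygen is the ester oxygen, so acylation and stereodefinition can coincide.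
Stereochemistry: 3R comes from the lipase in a lipase/ruthenium dynamic kinetic oleoylation of the racemic ring alcohol; polyene E geometry comes from E building blocks plus thermal equilibration; the Z alkene is bought with oleoyl chloride.
The C9 ketone is vinylated before that step, so the ruthenium hydride meets no second hydrogen acceptor and no Grignard reagent meets the ester.

Key step: step 7

Remark: carotenoid numbering is used (ring A = oxygenated ring, ring B = primed ring). C9 of 7, 11 and 12 is a stereocentre of no consequence; both epimers are carried and step 8 makes C9 trigonal. The C10 trienedial 17 is taken as a purchasable carotenoid building block.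

Step 1
Reactants: 1 (±)-α-ionone
Product: 2 α-ionone ethylene ketal
Conditions: HOCH2CH2OH, HC(OMe)3, p-TsOH·H2O (cat.), rt
Reagents that add atoms: ethylene glycol, OCCO
Why: Acid-catalysed ketalisation with an orthoester as water scavenger runs at room temperature without moving C4=C5 and takes the C9 carbonyl out of play, so that the ketone made in step 2 is the only one the hydride of step 3 can reduce.

Step 2
Reactants: 2 α-ionone ethylene ketal
Product: 3 3-oxo-α-ionone ethylene ketal
Conditions: tBuOOH (70% aq.), NaOCl (aq.), K2CO3, MeCN, −5 to 0 °C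
Reagents that add atoms: tert-butyl hydroperoxide, CC(C)(C)OO
Why: Radical allylic oxidation in which tert-butylperoxyl radicals abstract hydrogen from the open ring methylene C3 next to C4=C5 rather than from the crowded C6–H, after which the allylic tert-butyl peroxide collapses under carbonate to the enone (Kornblum–DeLaMare fragmentation) while the ketal is safe in the basic medium.

Step 3
Reactants: 3 3-oxo-α-ionone ethylene ketal
Product: 5 (±)-3-hydroxy-α-ionone (cis/trans mixture), via hydroxy ketal 4 (not isolated)
Conditions: iBu2AlH, CH2Cl2, −78 °C; then 0.3 M aq. HCl, THF, 0 °C to rt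
Reagents that add atoms: water, O
Why: 1,2-Reduction of the β,β-disubstituted cyclohexenone by iBu2AlH is followed in the same flask by mild acid hydrolysis of the allylic ketal, and the racemic cis/trans mixture at C3/C6 needs no control because C6 is flattened in step 4 and C3 is set in step 7.

Step 4
Reactants: 5 (±)-3-hydroxy-α-ionone
Product: 6 (±)-3-hydroxy-β-ionone
Conditions: KOH, MeOH, 50 °C, N2
Reagents that add atoms: none
Why: Base-catalysed conjugative alkene migration as in the classical α- to β-ionone isomerisation, in which the doubly allylic C6–H, vinylogously acidified by the C9 ketone, is removed and reprotonation at C4 gives the fully conjugated dienone, so that loss of the C6 centre merges both diastereomers into one racemate.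

Step 5
Reactants: 6 (±)-3-hydroxy-β-ionone
Product: 7 (±)-3-hydroxy-vinyl-β-ionol (both C9 epimers)
Conditions: CH2=CHMgBr (3 equiv), THF, −20 to 0 °C; aq. NH4Cl
Reagents that add atoms: vinylmagnesium bromide, C=C[Mg]Br
Why: Grignard 1,2-addition to the unhindered methyl ketone is the standard ionone to vinyl-ionol homologation, with the first equivalent consumed by the C3 hydroxyl and the new C9 centre formed without control because it disappears in step 8.

Step 6
Reactants: 8 oleoyl chloride; 9 4-chlorophenol
Product: 10 4-chlorophenyl oleate
Conditions: Et3N, DMAP (cat.), CH2Cl2, 0 °C to rt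
Reagents that add atoms: none
Why: Schotten–Baumann-type O-acylation of a phenol by an acid chloride gives an activated aryl ester whose leaving group is neither oxidised nor reduced by ruthenium hydrides, and the Z alkene is not touched.

Step 7
Reactants: 7 (±)-3-hydroxy-vinyl-β-ionol; 10 4-chlorophenyl oleate
Product: 12 (3R)-3-oleoyloxy-vinyl-β-ionol (both C9 epimers), via C3 ketone 11 (not isolated)
Conditions: 10 (1.5 equiv), Novozym 435 (immobilised Candida antarctica lipase B, dried), [Ru2(CO)4(μ-H)(C4Ph4COHOCC4Ph4)] (4 mol%), 2,4-dimethylpentan-3-ol (0.5 equiv), 4 Å MS, toluene, 70 °C, Ar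
Reagents that add atoms: none
Why: At 70 °C the diruthenium hydride dissociates into a 16-electron cyclopentadienone complex, which takes the O–H and C3–H hydrogens from either enantiomer of 7 to give ketone 11, and an 18-electron hydroxycyclopentadienyl hydride, which returns them to either face of C3, so that (3R)- and (3S)-7 interconvert while the tertiary C9 carbinol, lacking a carbinol hydrogen, stays out of the redox cycle. In parallel the active-site serine of the lipase is oleoylated by the aryl ester 10 and hands the acyl group to the C3 hydroxyl of the enantiomer that fits its stereopocket, which forms the O–C(acyl) bond irreversibly because 4-chlorophenol does not compete as a nucleophile and is inert to the ruthenium hydride. The closest known reaction type is the lipase/ruthenium dynamic kinetic resolution of secondary alcohols, cyclic ones included, with 4-chlorophenyl acetate as donor; no ring is closed. The C3 centre is controlled by the enzyme alone: C2H2 backed by the quaternary C1 acts as the large flank and the flat C4H2–C5(sp2) as the medium one, so the empirical size rule for lipases predicts the 3R alcohol as the fast one, in keeping with the known ability of this lipase to esterify 3R-configured xanthophyll rings with long-chain donors. The step needs acylation of the secondary and not the tertiary hydroxyl (lipases do not accept tertiary alcohols), a substrate free of any other hydrogen acceptor (the C9 ketone was turned into the vinyl carbinol in step 5) and no drift of C5=C6 into conjugation with the carbonyl of 11 (base-free medium, and 2,4-dimethylpentan-3-ol as a non-acylable hydrogen reservoir that keeps 11 at a low stationary level). The isolated Z alkene of the oleoyl chain and the terminal vinyl group offer no polar bond to the coordinatively saturated hydride and should pass unchanged.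

Step 8
Reactants: 12 (3R)-3-oleoyloxy-vinyl-β-ionol
Product: 13 ring A C15 phosphonium bromide
Conditions: PPh3·HBr, CH2Cl2, 0 °C to rt, dark
Reagents that add atoms: triphenylphosphine hydrobromide, c1ccc(cc1)[PH+](c1ccccc1)c1ccccc1.[Br-]
Why: Acid-induced ionisation of the tertiary bis-allylic alcohol gives a delocalised trienyl cation that PPh3 captures at the unhindered terminal carbon (SN1' allylic substitution, the standard vinyl-ionol to C15 Wittig salt conversion), which erases C9, and the alcohol-free solvent protects the C3 ester from transesterification.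

Step 9
Reactants: 14 β-ionone
Product: 15 (±)-vinyl-β-ionol
Conditions: CH2=CHMgBr (1.2 equiv), THF, −20 to 0 °C; aq. NH4Cl
Reagents that add atoms: vinylmagnesium bromide, C=C[Mg]Br
Why: The same Grignard 1,2-addition as in step 5 applies to the parent dienone, and the racemic carbinol centre is lost in the next step.

Step 10
Reactants: 15 (±)-vinyl-β-ionol
Product: 16 ring B C15 phosphonium bromide
Conditions: PPh3·HBr, MeOH, rt, dark
Reagents that add atoms: triphenylphosphine hydrobromide, c1ccc(cc1)[PH+](c1ccccc1)c1ccccc1.[Br-]
Why: SN1' substitution through the trienyl cation proceeds as in step 8 and should give the crystalline, predominantly 9E salt.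

Step 11
Reactants: 16 ring B C15 phosphonium bromide; 17 (2E,4E,6E)-2,7-dimethylocta-2,4,6-trienedial
Product: 19 all-E β-apo-12'-carotenal, via ylide 18 (not isolated)
Conditions: 17 (2 equiv), slow addition of 16, 1,2-epoxybutane, EtOH, reflux, Ar, dark; crystallisation
Reagents that add atoms: none
Why: In this Wittig olefination with an epoxide as proton scavenger, bromide opens the epoxide and the resulting alkoxide turns 16 into ylide 18 at a low stationary level in the presence of excess dialdehyde, which together with the lower electrophilicity of the longer polyenal favours mono-olefination, and the all-E aldehyde is collected by crystallisation.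

Step 12
Reactants: 13 ring A C15 phosphonium bromide; 19 β-apo-12'-carotenal
Product: 22 (3R)-β-cryptoxanthin oleate, via ylide 20 (not isolated), via 11Z isomer 21 (not isolated)
Conditions: 1,2-epoxybutane (solvent), reflux, Ar, dark; concentrate; heptane, reflux; chromatography on deactivated silica, crystallisation from acetone at −20 °C
Reagents that add atoms: none
Why: The Wittig olefination forms C11=C12 with the epoxide as proton scavenger so that no alkoxide or hydroxide builds up to cleave the oleate, the sterically strained 11Z isomer 21 relaxes thermally to the all-E polyene, and neither C3 nor the isolated Z alkene of the acyl chain responds to heating at this level.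

**Compound list**
1 | (±)-α-ionone, (E)-4-(2,6,6-trimethylcyclohex-2-en-1-yl)but-3-en-2-one | CC(=O)/C=C/C1C(C)=CCCC1(C)C | starting material
2 | α-ionone ethylene ketal, 2-methyl-2-[(E)-2-(2,6,6-trimethylcyclohex-2-en-1-yl)ethenyl]-1,3-dioxolane (racemic) | CC1(/C=C/C2C(C)=CCCC2(C)C)OCCO1 | intermediate
3 | 3-oxo-α-ionone ethylene ketal (racemic) | CC1(/C=C/C2C(C)=CC(=O)CC2(C)C)OCCO1 | intermediate
4 | 3-hydroxy-α-ionone ethylene ketal (racemic, cis/trans; not isolated) | CC1(/C=C/C2C(C)=CC(O)CC2(C)C)OCCO1 | intermediate
5 | (±)-3-hydroxy-α-ionone (cis/trans mixture) | CC(=O)/C=C/C1C(C)=CC(O)CC1(C)C | intermediate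
6 | (±)-3-hydroxy-β-ionone | CC(=O)/C=C/C1=C(C)CC(O)CC1(C)C | intermediate
7 | (±)-3-hydroxy-vinyl-β-ionol, (E)-1-(4-hydroxy-2,6,6-trimethylcyclohex-1-en-1-yl)-3-methylpenta-1,4-dien-3-ol (racemic at C3, both C9 epimers) | C=CC(C)(O)/C=C/C1=C(C)CC(O)CC1(C)C | intermediate
8 | oleoyl chloride, (9Z)-octadec-9-enoyl chloride | CCCCCCCC/C=C\CCCCCCCC(=O)Cl | starting material
9 | 4-chlorophenol | Oc1ccc(Cl)cc1 | starting material
10 | 4-chlorophenyl oleate | CCCCCCCC/C=C\CCCCCCCC(=O)Oc1ccc(Cl)cc1 | intermediate
11 | 3-oxo-vinyl-β-ionol, transient C3 ketone of the racemisation (both C9 epimers; not isolated) | C=CC(C)(O)/C=C/C1=C(C)CC(=O)CC1(C)C | intermediate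
12 | (3R)-3-oleoyloxy-vinyl-β-ionol, (1R)-4-[(1E)-3-hydroxy-3-methylpenta-1,4-dien-1-yl]-3,5,5-trimethylcyclohex-3-en-1-yl (9Z)-octadec-9-enoate (both C9 epimers) | CCCCCCCC/C=C\CCCCCCCC(=O)O[C@@H]1CC(C)=C(/C=C/C(C)(O)C=C)C(C)(C)C1 | intermediate
13 | [(2E,4E)-3-methyl-5-[(4R)-2,6,6-trimethyl-4-(oleoyloxy)cyclohex-1-en-1-yl]penta-2,4-dien-1-yl]triphenylphosphonium bromide | CCCCCCCC/C=C\CCCCCCCC(=O)O[C@@H]1CC(C)=C(/C=C/C(C)=C/C[P+](c2ccccc2)(c2ccccc2)c2ccccc2)C(C)(C)C1.[Br-] | intermediate
14 | β-ionone | CC(=O)/C=C/C1=C(C)CCCC1(C)C | starting material
15 | (±)-vinyl-β-ionol, (E)-3-methyl-1-(2,6,6-trimethylcyclohex-1-en-1-yl)penta-1,4-dien-3-ol | C=CC(C)(O)/C=C/C1=C(C)CCCC1(C)C | intermediate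
16 | [(2E,4E)-3-methyl-5-(2,6,6-trimethylcyclohex-1-en-1-yl)penta-2,4-dien-1-yl]triphenylphosphonium bromide | CC1=C(/C=C/C(C)=C/C[P+](c2ccccc2)(c2ccccc2)c2ccccc2)C(C)(C)CCC1.[Br-] | intermediate
17 | (2E,4E,6E)-2,7-dimethylocta-2,4,6-trienedial | O=C/C(C)=C/C=C/C=C(C)/C=O | starting material
18 | ylide of 16 (not isolated) | CC1=C(/C=C/C(C)=C/C=P(c2ccccc2)(c2ccccc2)c2ccccc2)C(C)(C)CCC1 | intermediate
19 | all-E β-apo-12'-carotenal, (2E,4E,6E,8E,10E,12E)-2,7,11-trimethyl-13-(2,6,6-trimethylcyclohex-1-en-1-yl)trideca-2,4,6,8,10,12-hexaenal | CC1=C(/C=C/C(C)=C/C=C/C(C)=C/C=C/C=C(C)/C=O)C(C)(C)CCC1 | intermediate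
20 | ylide of 13 (not isolated) | CCCCCCCC/C=C\CCCCCCCC(=O)O[C@@H]1CC(C)=C(/C=C/C(C)=C/C=P(c2ccccc2)(c2ccccc2)c2ccccc2)C(C)(C)C1 | intermediate
21 | (3R,11Z)-β-cryptoxanthin oleate (not isolated) | CCCCCCCC/C=C\CCCCCCCC(=O)O[C@@H]1CC(C)=C(/C=C/C(C)=C/C=C\C(C)=C\C=C\C=C(C)\C=C\C=C(C)\C=C\C2=C(C)CCCC2(C)C)C(C)(C)C1 | intermediate
22 | (3R)-β-cryptoxanthin oleate, all-E polyene, (9Z)-octadec-9-enoate | CCCCCCCC/C=C\CCCCCCCC(=O)O[C@@H]1CC(C)=C(/C=C/C(C)=C/C=C/C(C)=C/C=C/C=C(C)/C=C/C=C(C)/C=C/C2=C(C)CCCC2(C)C)C(C)(C)C1 | target

**Step count**
Total steps: 12.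
Longest linear sequence: 8 steps (1, 2, 3, 4, 5, 7, 8, 12), from α-ionone.

**Steps most likely to fail**

Step 7.
- The lipase may discriminate too weakly between the two ring methylene flanks at 70 °C, which would erode the enantiomeric purity.
- Acyl transfer to the ring alcohol may be slow. The C3 ketone would then accumulate and its C5=C6 bond would slip into conjugation.
- The tertiary carbinol may ionise on long heating.
- Fallback, from 7 back to 12: the metal is left out. Compound 7 is acylated with 10 and the same lipase in toluene at 30 °C to about half conversion, which gives 12 and leaves (3S)-3-hydroxy-vinyl-β-ionol F1. After chromatographic separation, F1 is esterified with oleic acid under Mitsunobu conditions (PPh3, DIAD, toluene, 0 °C). SN2 inversion at C3 turns it into 12 as well, and the hindered tertiary C9 hydroxyl is not activated. Both enantiomers thus still converge on the 3R ester, at low temperature and without a ketone intermediate.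

Step 12.
- The Z isomers (11Z from the olefination, 9Z carried in from the salt) may converge incompletely on the all-E polyene.
- The waxy ester may purify poorly by crystallisation.
- The oleate may be lost slowly to the alkoxide generated from the epoxide.
- Fallback, from 12 back to 22: PBr3 in Et2O at −10 °C converts the tertiary carbinol with allylic shift into (3R)-3-oleoyloxy-β-ionylideneethyl bromide F2. A Michaelis–Arbuzov reaction with P(OEt)3 gives diethyl (3R)-3-oleoyloxy-β-ionylideneethylphosphonate F3. Horner–Wadsworth–Emmons olefination of 19 with F3 (NaN(SiMe3)2, THF, −78 to 0 °C) then forms C11=C12 with the inherently higher E preference of phosphonate carbanions, giving 22 with a water-soluble phosphate instead of phosphine oxide.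

Step 11.
- Over-olefination at both aldehyde groups of the symmetrical dialdehyde may consume the salt and complicate the isolation of the mono-adduct.
- Fallback, from 17 back to 19: stoichiometric control is replaced by desymmetrisation with a protecting group. Compound 17 is treated with one equivalent of 2,2-dimethylpropane-1,3-diol (p-TsOH cat., toluene) and the mono-acetal (2E,4E,6E)-7-(5,5-dimethyl-1,3-dioxan-2-yl)-2-methylocta-2,4,6-trienal F4 is separated, with recycling of dialdehyde and bis-acetal. Wittig reaction of F4 with 16 under the conditions of step 11 gives β-apo-12'-carotenal neopentyl glycol acetal F5. Dilute aqueous acid in THF releases 19.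

**Further compounds**
F1 | step 7 | (3S)-3-hydroxy-vinyl-β-ionol (both C9 epimers) | O[C@H]1CC(C)=C(/C=C/C(C)(O)C=C)C(C)(C)C1
F2 | step 12 | (3R)-3-oleoyloxy-β-ionylideneethyl bromide | CCCCCCCC/C=C\CCCCCCCC(=O)O[C@@H]1CC(C)=C(/C=C/C(C)=C/CBr)C(C)(C)C1
F3 | step 12 | diethyl (3R)-3-oleoyloxy-β-ionylideneethylphosphonate | CCCCCCCC/C=C\CCCCCCCC(=O)O[C@@H]1CC(C)=C(/C=C/C(C)=C/CP(=O)(OCC)OCC)C(C)(C)C1
F4 | step 11 | (2E,4E,6E)-7-(5,5-dimethyl-1,3-dioxan-2-yl)-2-methylocta-2,4,6-trienal | O=C/C(C)=C/C=C/C=C(C)/C1OCC(C)(C)CO1
F5 | step 11 | β-apo-12'-carotenal neopentyl glycol acetal | CC1=C(/C=C/C(C)=C/C=C/C(C)=C/C=C/C=C(C)/C2OCC(C)(C)CO2)C(C)(C)CCC1
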